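**Strategy.** Ring D (D1 on the methine, D3 methyl, D4 methoxy, D5 H) is a phloroglucinol monomethyl ether. Its D1–D6 edge can be the C3–C2(=O) unit of a 4-phenyl-3,4-dihydrocoumarin built on ring A, whose lactone oxygen is the flavanone O1. The route rests on disconnecting D5–D6. A 3-[(E)-3-methoxy-2-methylbut-2-enoyl]-4-phenyldihydrocoumarin (benzyl ethers on ring A, iodine at the future C4a) is treated with base. In one operation ring D is closed and aromatised, the lactone is opened, and O1 is released as the only free ring A phenol, next to the iodide. Chromone annulation, asymmetric phenyl addition and hydrogenolysis complete the flavanone.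

Key step: step 11

Assumption: the sense of induction of (R)-DTBM-SEGPHOS in step 5 and of (R)-t-BuPyOx in step 13 is taken over from the parent 4-arylcoumarins and chromone; if a model run shows the opposite sense, the antipodal ligand is used.

Step 1
Reactants: 1 2,6-dimethoxytoluene
Product: 3 3,5-dimethoxy-4-methylphenol, via aryl pinacol boronate 2 (not isolated)
Conditions: [Ir(OMe)(cod)]2 (1.5 mol%), 4,4′-di-tert-butyl-2,2′-bipyridine (3 mol%), HBpin (1.5 equiv), THF, 80 °C; then KHSO5 (as 2KHSO5·KHSO4·K2SO4), acetone/H2O, 0 °C, 10 min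
Reagents that add atoms: potassium peroxymonosulfate, [K+].[O-]S(=O)(=O)OO (phenol oxygen); pinacolborane, CC1(C)OBOC1(C)C (boron group of 2 only)
Why: Sterically controlled iridium-catalysed C–H borylation should take place at the only C–H not flanked by a substituent (para to the methyl group), and peroxymonosulfate oxidation of boronate 2 in the same flask gives the phenol.

Step 2
Reactants: 3 3,5-dimethoxy-4-methylphenol; 4 ethyl phenylpropiolate
Product: 5 5,7-dimethoxy-6-methyl-4-phenyl-2H-chromen-2-one
Conditions: Pd(OAc)2 (2 mol%), CF3CO2H/CH2Cl2, rt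
Reagents that add atoms: none
Why: Acid-promoted hydroarylation of the alkynoate by the electron-rich phenol at either of its two equivalent ortho positions, followed by lactonisation (a Pechmann-type coumarin annulation), places phenyl at C4 and the methyl group para to the ring oxygen.

Step 3
Reactants: 5 5,7-dimethoxy-6-methyl-4-phenyl-2H-chromen-2-one
Product: 6 5,7-dihydroxy-6-methyl-4-phenyl-2H-chromen-2-one
Conditions: BBr3 (4 equiv), CH2Cl2, −78 °C → rt; H2O
Reagents that add atoms: none
Why: Lewis acid cleavage of both aryl methyl ethers, which the coumarin lactone tolerates, frees the two oxygens for protecting groups that can later be removed without touching the ring D methyl ether.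

Step 4
Reactants: 6 5,7-dihydroxy-6-methyl-4-phenyl-2H-chromen-2-one
Product: 7 5,7-bis(benzyloxy)-6-methyl-4-phenyl-2H-chromen-2-one
Conditions: BnBr (2.5 equiv), K2CO3, DMF, 60 °C
Reagents that add atoms: benzyl bromide, BrCc1ccccc1
Why: Williamson ether synthesis on both phenols; benzyl ethers withstand copper hydride, amide bases and palladium/CO chemistry and are removed last by hydrogenolysis.

Step 5
Reactants: 7 5,7-bis(benzyloxy)-6-methyl-4-phenyl-2H-chromen-2-one
Product: 8 (4R)-5,7-bis(benzyloxy)-6-methyl-4-phenylchroman-2-one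
Conditions: Cu(OAc)2·H2O (3 mol%), (R)-DTBM-SEGPHOS (3 mol%), (EtO)2MeSiH (3 equiv), t-BuOH (2 equiv), THF/toluene, rt
Reagents that add atoms: none
Why: Catalyst-controlled asymmetric 1,4-reduction of a 4-arylcoumarin by ligated copper hydride, in which the chiral bisphosphine selects the face of hydride delivery so that C4 becomes R and tert-butanol protonates the copper enolate before over-reduction to the lactol.

Step 6
Reactants: 8 (4R)-5,7-bis(benzyloxy)-6-methyl-4-phenylchroman-2-one
Product: 9 (4R)-5,7-bis(benzyloxy)-8-iodo-6-methyl-4-phenylchroman-2-one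
Conditions: N-iodosuccinimide (1.1 equiv), CF3CO2H (10 mol%), MeCN/CH2Cl2, 0 °C → rt, dark
Reagents that add atoms: N-iodosuccinimide, O=C1CCC(=O)N1I
Why: Electrophilic aromatic iodination at the only free ring A position, activated by both benzyloxy groups; iodine is chosen over bromine because the later carbonylative coupling at this doubly ortho-substituted, electron-rich carbon needs fast oxidative addition.

Step 7
Reactants: 10 methyl 2-methylacetoacetate
Product: 11 methyl (E)-3-methoxy-2-methylbut-2-enoate
Conditions: HC(OMe)3 (1.5 equiv), H2SO4 (cat.), MeOH, rt; then distil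
Reagents that add atoms: trimethyl orthoformate, COC(OC)OC
Why: Acid-catalysed ketalisation with the orthoformate and loss of methanol on distillation gives the conjugated enol ether, the (E) isomer (methoxy trans to the ester) being the thermodynamically favoured one.

Step 8
Reactants: 11 methyl (E)-3-methoxy-2-methylbut-2-enoate
Product: 12 (E)-3-methoxy-2-methylbut-2-enoic acid
Conditions: KOH (2 equiv), MeOH/H2O, 60 °C; then 1 M HCl to pH 3, 0 °C
Reagents that add atoms: potassium hydroxide, [K+].[OH-]
Why: Saponification of the ester, during which the enol ether is inert to hydroxide and the double bond geometry is kept; cold acidification avoids enol ether hydrolysis.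

Step 9
Reactants: 12 (E)-3-methoxy-2-methylbut-2-enoic acid
Product: 13 (E)-3-methoxy-2-methylbut-2-enoyl chloride
Conditions: (COCl)2 (1.2 equiv), DMF (cat.), CH2Cl2, 0 °C → rt; evaporate, use crude
Reagents that add atoms: oxalyl chloride, O=C(Cl)C(=O)Cl
Why: Vilsmeier-type activation of the acid gives the acid chloride, whose enol ether is deactivated toward HCl by conjugation with the carbonyl group.

Step 10
Reactants: 9 (4R)-5,7-bis(benzyloxy)-8-iodo-6-methyl-4-phenylchroman-2-one; 13 (E)-3-methoxy-2-methylbut-2-enoyl chloride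
Product: 14 (3R,4R)-5,7-bis(benzyloxy)-8-iodo-3-[(E)-3-methoxy-2-methylbut-2-enoyl]-6-methyl-4-phenylchroman-2-one
Conditions: LiN(SiMe3)2 (2.1 equiv), THF, −78 °C; 13 (1.1 equiv), −78 °C; AcOH, −78 °C
Reagents that add atoms: none
Why: Claisen-type C-acylation of the lithium lactone enolate by the acid chloride, the second equivalent of base taking up the acidic proton of the beta-keto lactone; the acyl group should enter anti to the C4 phenyl group (3,4-trans), but C3 is configurationally labile and is erased in step 11.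

Step 11
Reactants: 14 (3R,4R)-5,7-bis(benzyloxy)-8-iodo-3-[(E)-3-methoxy-2-methylbut-2-enoyl]-6-methyl-4-phenylchroman-2-one
Product: 16 2-[(S)-[2,4-bis(benzyloxy)-6-hydroxy-5-iodo-3-methylphenyl](phenyl)methyl]-5-methoxy-4-methylbenzene-1,3-diol, via cyclohexenedione 15 (not isolated)
Conditions: LiN(SiMe3)2 (3.5 equiv), THF (0.02 M), −78 °C → rt; AcOH (4 equiv), −20 °C
Reagents that add atoms: none
Why: Proposed new method: LiN(SiMe3)2 removes first the C3 proton between the two carbonyls and then, reversibly, a proton of the enol ether methyl group (future D5); this carbon adds to the lactone carbonyl (future D6), directly or after E1cB opening of the aryl ester to an acylketene, so that D5–D6 forms and the phenoxide that is O1 leaves, after which a third equivalent of base enolises cyclohexenedione 15 and ring D aromatises irreversibly. The closest known reaction type is the base-induced aromatising Claisen (Dieckmann-type) cyclisation of 3,5-dioxo ester polyanions and of their enol ethers to phloroglucinols, which has not been run with an aryl lactone as acyl donor. Ring D closes in a 6-exo-trig mode, the carbonyl oxygen and the departing aryloxy group lying outside the new ring. No stereocentre is formed: C3 becomes an aromatic carbon and the methine, never alpha to a carbonyl, is carried over unchanged (its descriptor changes from R to S only because ring D now outranks phenyl). The selectivity needed is attack by the terminal methyl carbon on the lactone carbonyl alone, secured by the (E)-enol ether, which holds that methyl group cis to the ketone, rules out O-cyclisation to a pyranone and fixes where methoxy, methyl and both hydroxyls end up, while HN(SiMe3)2 is too hindered to intercept the acyl donor.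

Step 12
Reactants: 16 2-[(S)-[2,4-bis(benzyloxy)-6-hydroxy-5-iodo-3-methylphenyl](phenyl)methyl]-5-methoxy-4-methylbenzene-1,3-diol; 17 trimethylsilylacetylene
Product: 20 5,7-bis(benzyloxy)-8-[(S)-(2,6-dihydroxy-4-methoxy-3-methylphenyl)(phenyl)methyl]-6-methyl-4H-chromen-4-one, via silyl ynone 18 (not isolated), via enaminone 19 (not isolated)
Conditions: PdCl2(dppf) (5 mol%), CO (1 atm), Et2NH (5 equiv), THF, 50 °C; then MeOH, 50 °C
Reagents that add atoms: carbon monoxide, [C-]#[O+]; diethylamine, CCNCC (nitrogen of 19 only)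
Why: Carbonylative Sonogashira coupling at the aryl iodide gives ynone 18, diethylamine and methanol convert it with loss of silicon into enaminone 19, and the ortho phenol O1 closes ring C by 6-endo addition–elimination (a known chromone annulation of 2-iodophenols); the ring D hydroxyls are shielded by the triarylmethyl carbon and should not intercept the acylpalladium species.

Step 13
Reactants: 20 5,7-bis(benzyloxy)-8-[(S)-(2,6-dihydroxy-4-methoxy-3-methylphenyl)(phenyl)methyl]-6-methyl-4H-chromen-4-one; 21 phenylboronic acid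
Product: 22 (2S)-5,7-bis(benzyloxy)-8-[(S)-(2,6-dihydroxy-4-methoxy-3-methylphenyl)(phenyl)methyl]-6-methyl-2-phenylchroman-4-one
Conditions: Pd(OCOCF3)2 (10 mol%), (R)-4-tert-butyl-2-(pyridin-2-yl)-4,5-dihydrooxazole ((R)-t-BuPyOx, 12 mol%), NH4PF6 (30 mol%), H2O (5 equiv), 21 (2.5 equiv), ClCH2CH2Cl, 60 °C, N2
Reagents that add atoms: none
Why: Asymmetric conjugate addition of an arylboronic acid to a chromone catalysed by cationic divalent palladium with a chiral pyridine-oxazoline (known for chromones to flavanones); the ligand should direct phenyl to the C2 face that gives 2S independently of the remote methine, and water protonates the palladium enolate so that no flavone forms.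

Step 14
Reactants: 22 (2S)-5,7-bis(benzyloxy)-8-[(S)-(2,6-dihydroxy-4-methoxy-3-methylphenyl)(phenyl)methyl]-6-methyl-2-phenylchroman-4-one
Product: 23 (2S)-8-[(S)-(2,6-dihydroxy-4-methoxy-3-methylphenyl)(phenyl)methyl]-5,7-dihydroxy-6-methyl-2-phenylchroman-4-one
Conditions: H2 (1 atm), 10% Pd/C, EtOAc/MeOH, rt
Reagents that add atoms: none
Why: Hydrogenolysis of the two benzyl ethers over palladium on carbon under neutral conditions, which the flavanone C2–O bond, the triarylmethane and both stereocentres are expected to survive at 1 atm and short reaction time.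

**Compound list**

1 | 2,6-dimethoxytoluene | COc1cccc(OC)c1C | starting material
2 | 2-(3,5-dimethoxy-4-methylphenyl)-4,4,5,5-tetramethyl-1,3,2-dioxaborolane | COc1cc(B2OC(C)(C)C(C)(C)O2)cc(OC)c1C | intermediate (not isolated)
3 | 3,5-dimethoxy-4-methylphenol | COc1cc(O)cc(OC)c1C | intermediate
4 | ethyl phenylpropiolate | CCOC(=O)C#Cc1ccccc1 | starting material
5 | 5,7-dimethoxy-6-methyl-4-phenyl-2H-chromen-2-one | O=C1C=C(c2ccccc2)c2c(OC)c(C)c(OC)cc2O1 | intermediate
6 | 5,7-dihydroxy-6-methyl-4-phenyl-2H-chromen-2-one | O=C1C=C(c2ccccc2)c2c(O)c(C)c(O)cc2O1 | intermediate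
7 | 5,7-bis(benzyloxy)-6-methyl-4-phenyl-2H-chromen-2-one | O=C1C=C(c2ccccc2)c2c(OCc3ccccc3)c(C)c(OCc3ccccc3)cc2O1 | intermediate
8 | (4R)-5,7-bis(benzyloxy)-6-methyl-4-phenylchroman-2-one | O=C1C[C@H](c2ccccc2)c2c(OCc3ccccc3)c(C)c(OCc3ccccc3)cc2O1 | intermediate
9 | (4R)-5,7-bis(benzyloxy)-8-iodo-6-methyl-4-phenylchroman-2-one | O=C1C[C@H](c2ccccc2)c2c(OCc3ccccc3)c(C)c(OCc3ccccc3)c(I)c2O1 | intermediate
10 | methyl 2-methylacetoacetate | COC(=O)C(C)C(C)=O | starting material
11 | methyl (E)-3-methoxy-2-methylbut-2-enoate | CO/C(C)=C(C)/C(=O)OC | intermediate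
12 | (E)-3-methoxy-2-methylbut-2-enoic acid | CO/C(C)=C(C)/C(=O)O | intermediate
13 | (E)-3-methoxy-2-methylbut-2-enoyl chloride | CO/C(C)=C(C)/C(=O)Cl | intermediate
14 | (3R,4R)-5,7-bis(benzyloxy)-8-iodo-3-[(E)-3-methoxy-2-methylbut-2-enoyl]-6-methyl-4-phenylchroman-2-one (3,4-trans; C3 epimerisable) | CO/C(C)=C(C)/C(=O)[C@@H]1C(=O)Oc2c(I)c(OCc3ccccc3)c(C)c(OCc3ccccc3)c2[C@H]1c1ccccc1 | intermediate
15 | 2-[(R)-[2,4-bis(benzyloxy)-6-hydroxy-5-iodo-3-methylphenyl](phenyl)methyl]-5-methoxy-4-methylcyclohex-4-ene-1,3-dione (ring carbon 2 unassigned; present as its enolate) | COC1=C(C)C(=O)C(C(=O)C1)[C@H](c1ccccc1)c1c(OCc2ccccc2)c(C)c(OCc2ccccc2)c(I)c1O | intermediate (not isolated)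
16 | 2-[(S)-[2,4-bis(benzyloxy)-6-hydroxy-5-iodo-3-methylphenyl](phenyl)methyl]-5-methoxy-4-methylbenzene-1,3-diol | COc1cc(O)c([C@H](c2ccccc2)c2c(OCc3ccccc3)c(C)c(OCc3ccccc3)c(I)c2O)c(O)c1C | intermediate
17 | trimethylsilylacetylene | C#C[Si](C)(C)C | starting material
18 | 1-[2,4-bis(benzyloxy)-5-[(S)-(2,6-dihydroxy-4-methoxy-3-methylphenyl)(phenyl)methyl]-6-hydroxy-3-methylphenyl]-3-(trimethylsilyl)prop-2-yn-1-one | COc1cc(O)c([C@H](c2ccccc2)c2c(OCc3ccccc3)c(C)c(OCc3ccccc3)c(C(=O)C#C[Si](C)(C)C)c2O)c(O)c1C | intermediate (not isolated)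
19 | (E)-1-[2,4-bis(benzyloxy)-5-[(S)-(2,6-dihydroxy-4-methoxy-3-methylphenyl)(phenyl)methyl]-6-hydroxy-3-methylphenyl]-3-(diethylamino)prop-2-en-1-one | COc1cc(O)c([C@H](c2ccccc2)c2c(OCc3ccccc3)c(C)c(OCc3ccccc3)c(C(=O)/C=C/N(CC)CC)c2O)c(O)c1C | intermediate (not isolated)
20 | 5,7-bis(benzyloxy)-8-[(S)-(2,6-dihydroxy-4-methoxy-3-methylphenyl)(phenyl)methyl]-6-methyl-4H-chromen-4-one | COc1cc(O)c([C@H](c2ccccc2)c2c(OCc3ccccc3)c(C)c(OCc3ccccc3)c3c2OC=CC3=O)c(O)c1C | intermediate
21 | phenylboronic acid | OB(O)c1ccccc1 | starting material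
22 | (2S)-5,7-bis(benzyloxy)-8-[(S)-(2,6-dihydroxy-4-methoxy-3-methylphenyl)(phenyl)methyl]-6-methyl-2-phenylchroman-4-one | COc1cc(O)c([C@H](c2ccccc2)c2c(OCc3ccccc3)c(C)c(OCc3ccccc3)c3c2O[C@H](c2ccccc2)CC3=O)c(O)c1C | intermediate
23 | (2S)-8-[(S)-(2,6-dihydroxy-4-methoxy-3-methylphenyl)(phenyl)methyl]-5,7-dihydroxy-6-methyl-2-phenylchroman-4-one | COc1cc(O)c([C@H](c2ccccc2)c2c(O)c(C)c(O)c3c2O[C@H](c2ccccc2)CC3=O)c(O)c1C | target

**Step count.** Total: 14 steps. Longest linear sequence: 11 steps (steps 1–6 and 10–14, from 2,6-dimethoxytoluene); the acid chloride branch is 3 steps (7–9).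

**Steps most likely to fail**

Step 11. The second deprotonation at the enol ether methyl group may stay too unfavourable for ring closure, leaving the mono-enolate inert. Alternatively, the reversibly opened acyl donor may be consumed by intermolecular acylation or by retro-Claisen loss of the side chain. The fallback sets out from 9 and runs the same cyclisation in its established form on an alkyl ester. Methanolysis of the lactone (NaOMe, MeOH, 0 °C; evaporate) and silylation of the liberated phenoxide (t-BuMe2SiCl, imidazole, DMF) should give methyl (3R)-3-[2,4-bis(benzyloxy)-6-(tert-butyldimethylsilyloxy)-5-iodo-3-methylphenyl]-3-phenylpropanoate F1. C-acylation of its lithium enolate with 13 (LiN(SiMe3)2, THF, −78 °C) gives methyl (E)-2-[(R)-[2,4-bis(benzyloxy)-6-(tert-butyldimethylsilyloxy)-5-iodo-3-methylphenyl](phenyl)methyl]-5-methoxy-4-methyl-3-oxohex-4-enoate F2. Aromatising Claisen cyclisation with methoxide as leaving group (LiN(iPr)2, THF, −78 → 0 °C) gives 2-[(S)-[2,4-bis(benzyloxy)-6-(tert-butyldimethylsilyloxy)-5-iodo-3-methylphenyl](phenyl)methyl]-5-methoxy-4-methylbenzene-1,3-diol F3. Desilylation (Bu4NF, AcOH, THF, 0 °C) comes back to the route at 16.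

Step 10. The aryl lactone enolate may be acylated on oxygen, may open to a ketene phenoxide before the acid chloride arrives, or the excess amide base may consume the acid chloride. The fallback sets out from 9 and separates enolate formation from acylation. Trapping the enolate (LiN(SiMe3)2, Me3SiCl, THF, −78 °C; non-aqueous work-up) gives the ketene silyl acetal (4R)-5,7-bis(benzyloxy)-8-iodo-6-methyl-4-phenyl-2-(trimethylsilyloxy)-4H-chromene F4. This is C-acylated under neutral conditions with 13 (ZnBr2 cat., CH2Cl2, 0 °C → rt; Mukaiyama-type acylation of a ketene silyl acetal) and comes back to the route at 14.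

Step 13. Facial selectivity at C2 may be poor, because the bulky C8 substituent and the remote methine can oppose the ligand, and addition to the electron-rich chromone may be slow. The fallback sets out from 20 and gives up catalyst control. Conjugate addition of 21 with an achiral catalyst (Pd(OCOCF3)2, 2,2′-bipyridine, aqueous AcOH/THF, 60 °C) should give 22 together with its C2 epimer (2R)-5,7-bis(benzyloxy)-8-[(S)-(2,6-dihydroxy-4-methoxy-3-methylphenyl)(phenyl)methyl]-6-methyl-2-phenylchroman-4-one F5. The two are diastereomers and should be separable by preparative chromatography. F5 is recycled by base-mediated ring opening and reclosure (NaOAc, EtOH, reflux) through the chalcone (E)-1-[2,4-bis(benzyloxy)-5-[(S)-(2,6-dihydroxy-4-methoxy-3-methylphenyl)(phenyl)methyl]-6-hydroxy-3-methylphenyl]-3-phenylprop-2-en-1-one F6 and separated again. The fallback comes back to the route at 22.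

**Further compounds**

F1 | step 11 | methyl (3R)-3-[2,4-bis(benzyloxy)-6-(tert-butyldimethylsilyloxy)-5-iodo-3-methylphenyl]-3-phenylpropanoate | COC(=O)C[C@H](c1ccccc1)c1c(OCc2ccccc2)c(C)c(OCc2ccccc2)c(I)c1O[Si](C)(C)C(C)(C)C
F2 | step 11 | methyl (E)-2-[(R)-[2,4-bis(benzyloxy)-6-(tert-butyldimethylsilyloxy)-5-iodo-3-methylphenyl](phenyl)methyl]-5-methoxy-4-methyl-3-oxohex-4-enoate (C2 epimers) | COC(=O)C(C(=O)/C(C)=C(C)/OC)[C@H](c1ccccc1)c1c(OCc2ccccc2)c(C)c(OCc2ccccc2)c(I)c1O[Si](C)(C)C(C)(C)C
F3 | step 11 | 2-[(S)-[2,4-bis(benzyloxy)-6-(tert-butyldimethylsilyloxy)-5-iodo-3-methylphenyl](phenyl)methyl]-5-methoxy-4-methylbenzene-1,3-diol | COc1cc(O)c([C@H](c2ccccc2)c2c(OCc3ccccc3)c(C)c(OCc3ccccc3)c(I)c2O[Si](C)(C)C(C)(C)C)c(O)c1C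
F4 | step 10 | (4R)-5,7-bis(benzyloxy)-8-iodo-6-methyl-4-phenyl-2-(trimethylsilyloxy)-4H-chromene | C[Si](C)(C)OC1=C[C@H](c2ccccc2)c2c(OCc3ccccc3)c(C)c(OCc3ccccc3)c(I)c2O1
F5 | step 13 | (2R)-5,7-bis(benzyloxy)-8-[(S)-(2,6-dihydroxy-4-methoxy-3-methylphenyl)(phenyl)methyl]-6-methyl-2-phenylchroman-4-one | COc1cc(O)c([C@H](c2ccccc2)c2c(OCc3ccccc3)c(C)c(OCc3ccccc3)c3c2O[C@@H](c2ccccc2)CC3=O)c(O)c1C
F6 | step 13 | (E)-1-[2,4-bis(benzyloxy)-5-[(S)-(2,6-dihydroxy-4-methoxy-3-methylphenyl)(phenyl)methyl]-6-hydroxy-3-methylphenyl]-3-phenylprop-2-en-1-one | COc1cc(O)c([C@H](c2ccccc2)c2c(OCc3ccccc3)c(C)c(OCc3ccccc3)c(C(=O)/C=C/c3ccccc3)c2O)c(O)c1C
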